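**Assumption:** Cathafuran C (1) has no stereocenters. The chromene C3=C4 is endocyclic and therefore cis. "Single enantiomer" is moot, and no step needs to set or protect a stereocenter.

## Retrosynthesis
1. Cathafuran C (1) is made by forming the furan ring last, via Sonogashira coupling and 5-endo-dig cyclisation of aryl alkyne 2 with 4-iodoresorcinol (3).
2. Alkyne 2 comes from chromene aldehyde 4 by Ohira–Bestmann homologation.
3. The pyran ring of 4 is formed by propargyl Claisen rearrangement and 6π-oxa-electrocyclisation of aryl ether 5.
4. Ether 5 comes from O-propargylation of prenyl resorcinol 6. Compound 6 comes from allyl compound 7 by cross-metathesis, and 7 from aromatic Claisen rearrangement of mono-allyl ether 8.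
5. Ether 8 comes from mono-allylation of symmetrical 3,5-dihydroxybenzaldehyde (9), whose CHO carbon becomes benzofuran C2. Ring-formation order: prenyl arm, then pyran, then furan.

## Forward synthesis

**Step 1**
Reactants: 9 (3,5-dihydroxybenzaldehyde); 10 (allyl bromide)
Product: 8 (3-(allyloxy)-5-hydroxybenzaldehyde)
Conditions: 10 (0.9 equiv), K2CO3, acetone, reflux
Reagents that add atoms: allyl bromide, C=CCBr
Why: Williamson etherification of a symmetrical diol, where statistical mono-alkylation gives 8 and the bis-ether and recovered 9 are separable. No stereocenter is involved.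

**Step 2**
Reactants: 8
Product: 7 (2-allyl-3,5-dihydroxybenzaldehyde)
Conditions: PhNEt2, 210 °C (or microwave), 2 h
Reagents that add atoms: none
Why: Aromatic Claisen [3,3] rearrangement. The CHO group favours the adjacent ortho position (C2), and the meta OH favours the position para to it (also C2), so C2 is preferred over C4. The minor C4 isomer is removed by chromatography.

**Step 3**
Reactants: 7; 11 (2-methyl-2-butene)
Product: 6 (3,5-dihydroxy-2-(3-methylbut-2-en-1-yl)benzaldehyde)
Conditions: Hoveyda–Grubbs II (5 mol %), 11 (20 equiv), CH2Cl2, 40 °C, sealed tube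
Reagents that add atoms: 2-methyl-2-butene, CC=C(C)C (supplies the =CMe2 terminus; propene is lost)
Why: Olefin cross-metathesis converts the terminal allyl alkene into the trisubstituted prenyl alkene. The free phenols and the aldehyde are tolerated, and no stereocenter is formed.

**Step 4**
Reactants: 6; 12 (3-chloro-3-methylbut-1-yne)
Product: 5 (3-hydroxy-5-[(2-methylbut-3-yn-2-yl)oxy]-2-(3-methylbut-2-en-1-yl)benzaldehyde)
Conditions: 12 (3 equiv), K2CO3, KI, CuI (10 mol %), DMF, 60 °C
Reagents that add atoms: 3-chloro-3-methylbut-1-yne, CC(C)(Cl)C#C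
Why: Cu-catalysed O-alkylation with a tertiary propargylic chloride. It goes selectively on the unhindered 5-OH, because the 3-OH is flanked by the prenyl group.

**Step 5**
Reactants: 5
Product: 4 (7-hydroxy-2,2-dimethyl-6-(3-methylbut-2-en-1-yl)-2H-chromene-5-carbaldehyde)
Conditions: PhNEt2, 190 °C, 3 h
Reagents that add atoms: none
Why: Propargyl Claisen rearrangement to the allenyl dienone, then enolisation, 1,5-H shift and 6π-oxa-electrocyclisation gives the 2,2-dimethyl-2H-chromene. As in step 2, the CHO and the meta OH both direct cyclisation to C6, the carbon between the ether oxygen and the CHO-bearing carbon. This gives the 5-formyl chromene, with the ring double bond necessarily cis.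

**Step 6**
Reactants: 4; 13 (Bestmann–Ohira reagent)
Product: 2 (5-ethynyl-2,2-dimethyl-6-(3-methylbut-2-en-1-yl)-2H-chromen-7-ol)
Conditions: 13 (2.5 equiv), K2CO3, MeOH, rt, 12 h
Reagents that add atoms: dimethyl (1-diazo-2-oxopropyl)phosphonate, CC(=O)C(=[N+]=[N-])P(=O)(OC)OC (supplies the terminal alkyne carbon)
Why: Ohira–Bestmann one-carbon alkynylation of the aldehyde. The mild base leaves the phenol, chromene and prenyl groups intact, and extra reagent compensates for the phenol and the hindered 2,6-disubstituted aldehyde.

**Step 7**
Reactants: 2; 3 (4-iodoresorcinol)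
Product: 1 (Cathafuran C)
Conditions: PdCl2(PPh3)2 (5 mol %), CuI (10 mol %), Et3N, DMF, 80 °C, 12 h
Reagents that add atoms: none (both coupling partners are listed reactants)
Why: Sonogashira coupling gives the o-alkynylphenol, which undergoes Pd/Cu-mediated 5-endo-dig O-cyclisation in the same pot. Cyclisation occurs through the OH ortho to the alkyne, so the remaining OH ends up at benzofuran C6. The small, linear alkyne tolerates the 2,6-disubstituted aryl group, and no stereocenter is involved.

## Compound list
1 | Cathafuran C | CC(C)=CCc1c(O)cc2c(c1-c1cc3ccc(O)cc3o1)C=CC(C)(C)O2 | target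
2 | 5-ethynyl-2,2-dimethyl-6-(3-methylbut-2-en-1-yl)-2H-chromen-7-ol | CC(C)=CCc1c(O)cc2OC(C)(C)C=Cc2c1C#C | intermediate
3 | 4-iodobenzene-1,3-diol (4-iodoresorcinol) | Oc1ccc(I)c(O)c1 | starting material
4 | 7-hydroxy-2,2-dimethyl-6-(3-methylbut-2-en-1-yl)-2H-chromene-5-carbaldehyde | CC(C)=CCc1c(O)cc2OC(C)(C)C=Cc2c1C=O | intermediate
5 | 3-hydroxy-5-[(2-methylbut-3-yn-2-yl)oxy]-2-(3-methylbut-2-en-1-yl)benzaldehyde | CC(C)=CCc1c(O)cc(OC(C)(C)C#C)cc1C=O | intermediate
6 | 3,5-dihydroxy-2-(3-methylbut-2-en-1-yl)benzaldehyde | CC(C)=CCc1c(O)cc(O)cc1C=O | intermediate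
7 | 2-allyl-3,5-dihydroxybenzaldehyde | C=CCc1c(O)cc(O)cc1C=O | intermediate
8 | 3-(allyloxy)-5-hydroxybenzaldehyde | C=CCOc1cc(O)cc(C=O)c1 | intermediate
9 | 3,5-dihydroxybenzaldehyde | O=Cc1cc(O)cc(O)c1 | starting material
10 | allyl bromide | C=CCBr | starting material (reagent)
11 | 2-methyl-2-butene | CC=C(C)C | starting material (reagent)
12 | 3-chloro-3-methylbut-1-yne | CC(C)(Cl)C#C | starting material (reagent)
13 | dimethyl (1-diazo-2-oxopropyl)phosphonate (Bestmann–Ohira reagent) | CC(=O)C(=[N+]=[N-])P(=O)(OC)OC | starting material (reagent)

**Total step count:** 7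
**Longest linear sequence:** 7 steps (9 → 8 → 7 → 6 → 5 → 4 → 2 → 1)

## Three steps most likely to fail
1. **Step 5 (propargyl Claisen/6π, with the same regiochemistry issue in step 2).** Cyclisation could go to C4, giving the 5-hydroxychromene, or the substrate could decompose at 190 °C.
   *Fallback:* Reorder the sequence. Make the chromene first by propargylation and Claisen of mono-ether of 9, then install the prenyl arm by O-allylation, Claisen and cross-metathesis.
2. **Step 3 (cross-metathesis on a hindered, phenol-bearing allylarene).** It may give olefin isomerisation or low conversion.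
   *Fallback:* Skip the allyl/Claisen/metathesis sequence (steps 1–3). Prenylate 9 directly at C2 with prenyl bromide under aqueous NaOH, or with prenol and BF3·OEt2, and separate the regioisomers.
3. **Step 7 (Sonogashira/cyclisation on a hindered alkyne with a free-OH electron-rich iodide).** It may give alkyne homocoupling or stop at the uncyclised alkynylphenol.
   *Fallback:* Use a Wittig route instead. Couple aldehyde 4 with (2-hydroxy-4-MOMO-benzyl)triphenylphosphonium bromide to give the 2-hydroxystilbene, cyclise oxidatively with PIDA or I2, and remove the MOM group under mild acid.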